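The slow part of these runs is the late fall of target after its early peak, and two chemists dispute where that fall ends in red, the flask asked about.

| flask | starting material | capture agent | remark | time |
|---|---|---|---|---|
| red | 0.14 M | 2.8 mM | the very flask that is asked about, followed so far |  |
| green | 0.14 M | 1.9 mM | run made earlier |  |
| flask | 0.14 M | 2.80 mM |  | 8.0 min |

- red (time / min: target / %, starting material / %): 0.250: 21.6, 23.7; 0.333: 26.2, 17.7; 0.500: 29.2, 9.2; 0.833: 33.8, 3.9; 1.00: 32.8, 2.9; 1.50: 33.2, 0; 2.50: 28.0, 0
- green (time / min: target / %, starting material / %): 0.250: 22.3, 25.4; 0.417: 28.8, 12.9; 0.667: 33.4, 5.0; 1.33: 34.1, 0; 2.00: 30.9, 0.3; 3.00: 26.8, 0; 6.00: 25.6, 1.6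

(standard deviation of a reading: 1 percentage point)

- the best time, 8.0 min at the latest, for target
- the amount of target, in percent of the starting material charged, at that time
- the first time at which target reaches 16%, in the same percent, in min



The first holds that capture agent consumes target, so red, with more agent than green, must end lower. The second divides the charges. Her quantity is the capacity C, 2.00% in red and 1.36% in green, the charge of capture agent over the charge of starting material: the most the agent can bind, one for one, in percent of the starting material charged. In the green readings target falls 8.5 percentage points between 1.33 min and 6.00 min, more than C, so on her count, within the scatter, about 7.1 points of that fall went elsewhere. Green's flat end then looks like a balance that target approaches.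

I side with her and commit for red to a peak like the reading of 33.8% at 0.833 min, and to a level at 8.0 min no lower than green's last reading less C, 23.6%.

The forecast, on the first side, gives 33.8% at 1.1 min, the asked level at 0.155 min, and says “Red, with more agent, should therefore fall further, to about 21% by 8 min”.

Red gives 32.8% at 0.988 min and the asked level at 0.148 min. At 8.00 min target stands at 23.8%, a fall of 9 points against C of 2.00%, with 59% of the capture agent left. The first view gets its region at long times: at 80.0 min red has 22.8% target, 1.06% of its capture agent left and 1.98% trapped intermediate, nearly all of C.

    2 starting material → self-condensation product (k = 0.330 M⁻¹ s⁻¹)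
    open intermediate ⇌ target (K = 2.20, k = 0.520 s⁻¹)
    starting material → open intermediate (k = 0.0480 s⁻¹)
    open intermediate + capture agent → trapped intermediate (k = 0.0640 M⁻¹ s⁻¹)
    open intermediate ⇌ isomer of the product (K = 2.00, k = 0.00860 s⁻¹)

In red, open intermediate has a half-life of 1.3 min towards isomer of the product by that forward step alone, against 64 min towards trapped intermediate, pseudo-first-order with capture agent as charged. At 8.00 min red holds 20.4% isomer of the product and 0.817% trapped intermediate.

The neighbour flask, charged with 0.056 M of starting material, has C of 5.00%, the most its capture agent can account for. Its target stands at 43.4% at best and at 31.6% at 8.00 min, a difference of 12 points, more than its C, with 1.21% trapped intermediate and 76% of the agent left.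

All runs stem from a simulated flask from invented constants, and the scatter is random.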